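Start with the easy step: put every target reading on the fraction of the charge. At 80.0 s, Saturday's run at 0.40 M reads 13.3 % and Sunday's at 0.60 M reads 12.6 %, a gap smaller than the scatter of 1 percentage point. So pool the two runs, and assume the same curve at 0.80 M.

| setting | Saturday's | Sunday's | theta | zeta |
|---|---|---|---|---|
| substrate | 0.40 M | 0.60 M | 0.80 M | 0.80 M |
| gas | 180 mM (held) | 180 mM (held) | 180 mM (held) | 180 mM (held) |
| remark | run made earlier | run made earlier |  |  |
| time |  |  | 2.0 min | 5.0 min |

- Saturday's (time / s: target / %): 10.0: 0.1; 12.0: 1.1; 20.0: 0; 30.0: 2.2; 40.0: 4.2; 60.0: 9.8; 80.0: 13.3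
- Sunday's (time / s: target / %): 10.0: 0; 12.0: 1.2; 20.0: 1.6; 30.0: 3.0; 50.0: 6.6; 80.0: 12.6

(scatter of a reading: 1 percentage point)

- the numbers in the tables scatter with a standard deviation of 1 percentage point
- at the start none of the gas is in solution

* which of the two there is more of at the end, theta (target / isomer of the product)
* which of the two there is more of at the end, zeta (target / isomer of the product)
* final target, as a percentage of the substrate charged, in theta
* final target, as a percentage of the substrate charged, in zeta

Now climb the ladder of times. Define the target clock 0.00225 s⁻¹ as the pseudo-first-order constant on the fraction not yet target, read between the pooled readings at 30.0 s and 80.0 s. Run that line back to zero for the lag, 18.3 s. The first rung is the lag, shorter than theta's 2.0 min, so count it as over. The next rung is the clock's life, its inverse, 445 s, longer than zeta's 5.0 min, so by this clock neither flask stands on the flat of its curve.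

Take one minus the exponential of minus the clock times the time past the lag. My reckoning gives 20.4 % target for theta and 46.9 % for zeta. No isomer was read, so I commit to no order: for theta my reckoning leaves 79.6 % of the charge not target, which is room for isomer to lead. The forecast gives 19 % and 44 %, each below mine, names target and target as the larger, and holds the isomer minor: “I assume it stays minor”.

Theta gives 21.9 % target against 31.3 % isomer of the product, and zeta gives 45.4 % against 40.1 %.

    substrate ⇌ tautomer (K = 4.70, k = 0.00950 s⁻¹)
    substrate + partner → isomer of the product (k = 0.0380 M⁻¹ s⁻¹)
    partner + tautomer → target (k = 0.0520 M⁻¹ s⁻¹)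
    gas ⇌ partner, rate k4*(csat - [partner]) (kL = 0.160 s⁻¹)
    tautomer → decomposed reagent (k = 0.00100 s⁻¹)

The forecast's order fails in theta and holds in zeta. At 1.00 min, theta already held 20.8 % isomer against 8.35 % target. Between theta's reading and zeta's, flasks of one charge, the same measure gives 0.00199 s⁻¹ against the clock's 0.00225 s⁻¹.

Now take the neighbour, theta's flask read at 3.0 min: the clock gives 30.5 % target. The computed flask holds 33.0 %.

(Readings and results are simulated for an exercise, and the scatter is random.)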